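| flask | starting complex | incoming ligand | leaving ligand | temperature | remark | time |
|---|---|---|---|---|---|---|
| delta | 20 mM | 20 mM | 40 mM | 25 °C | the very flask that is asked about, followed so far |  |
| alpha | 20 mM | 20 mM | 80 mM | 10 °C | run made earlier |  |
| flask | 20 mM | 20.0 mM | 40.0 mM | 25 °C |  | 20 h |

| run | time / h | complex with one exchanged / % | starting complex / % |
|---|---|---|---|
| delta | 2.50 | 27.2 | 30.6 |
| delta | 5.00 | 26.6 | 31.3 |
| delta | 8.00 | 29.4 | 31.4 |
| delta | 10.0 | 26.9 | 31.7 |
| delta | 12.0 | 28.7 | 29.8 |
| delta | 15.0 | 25.3 | 28.7 |
| alpha | 0.500 | 36.3 | 36.0 |
| alpha | 2.00 | 28.4 | 35.6 |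
| alpha | 3.00 | 25.2 | 37.0 |
| alpha | 4.00 | 21.6 | 35.3 |
| alpha | 6.00 | 18.4 | 34.3 |
| alpha | 8.00 | 16.4 | 36.2 |

(readings scatter by 1 percentage point)

- additions bring no volume worth counting

- green: change nothing and wait 6.0 h more
- red: at 20 h take out 90 % of the leaving ligand then present, then wait 6.0 h
- grey: at 20 h raise the temperature by 15 K, then wait 6.0 h
- blue: at 20 h add incoming ligand, 100 % of the amount charged, then wait 6.0 h

- complex with one exchanged, in percent of the starting complex first charged, at 20 h
- the option that brings most further complex with one exchanged ("none" if no option brings more than 2 percentage points) (green / red / grey / blue / none)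
- complex with one exchanged present, in percent of the starting complex first charged, after green
- complex with one exchanged present, in percent of the starting complex first charged, after red

Note for the bench, delta flask:

1. The product, complex with one exchanged, has stood near 27.4 % since 2.50 h, and starting complex near 30.6 %. So we expect 27.4 % at 20 h, and the same after green.

2. Of what has left the starting complex, 39.4 % stands as product. This product share is what we carry.

3. In alpha, the product fell from 36.3 % to 16.4 % while starting complex stayed near 36.2 %. The product therefore passes on to something unseen, and its share at the last reading is 25.7 %. Alpha differs from delta in leaving ligand too, 80 mM against 40 mM, so laying the lower share to its 10 °C is our assumption.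

4. Leave red alone: starting complex did not rise in alpha, so we see no way back for removal to block, and we expect 27.4 % after red. Blue meets 30.6 % of starting complex and 27.4 % of product, so it can use up product as well as make it; we expect little.

5. Warm it. Going round once more, unseen per product is 2.89 in alpha and 1.54 here. The same factor over the next 15 K gives a share of 55.0 %, a gain of 11 percentage points, so we choose grey.

The forecast gave 27 % at 20 h, 26.8 % after green and 32 % after red, and it chose blue, differing from us on red and on the choice: “Blue edges red, uncertainly”.

The flask gives 27.0 % at 20 h, 27.0 % after green and 27.0 % after red; grey is best.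

    complex with three exchanged + incoming ligand → leaving ligand + complex with four exchanged (k = 52.9 L mol⁻¹ min⁻¹, Ea = 39.0 kJ mol⁻¹)
    starting complex + incoming ligand → leaving ligand + complex with one exchanged (k = 24.1 L mol⁻¹ min⁻¹, Ea = 61.0 kJ mol⁻¹)
    complex with one exchanged ⇌ isomer of the product (K = 0.855, k = 0.0272 min⁻¹, Ea = 89.0 kJ mol⁻¹, ΔH = −31.0 kJ mol⁻¹)
    complex with two exchanged + incoming ligand → leaving ligand + complex with three exchanged (k = 12.3 L mol⁻¹ min⁻¹, Ea = 43.0 kJ mol⁻¹)
    starting complex → decomposition product (k = 5.19 × 10⁻⁵ min⁻¹, Ea = 111 kJ mol⁻¹)
    complex with one exchanged + incoming ligand → leaving ligand + complex with two exchanged (k = 12.4 L mol⁻¹ min⁻¹, Ea = 42.0 kJ mol⁻¹)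
    2 incoming ligand → homo dimer (k = 1.47 L mol⁻¹ min⁻¹, Ea = 65.0 kJ mol⁻¹)
    (constants at 25 °C)

Grey adds 7.1 points, against our 11 points, and blue changes the product by −1.7 points. The forward step from product to its isomer, its way back not counted, has a half-life of 0.42 h, shorter than 20 h. At 20.0 h the flask holds 27.0 % of product beside 23.1 % of isomer, with incoming ligand, the limiting reagent, at 0 %, and the product share stands at 38.1 %. In the repeat of this flask at 10 °C, starting complex stands at 35.7 % at 20.0 h, so the share read from alpha's last reading gives 16.5 % of product, and that repeat holds 15.8 %.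

Readings and results come from a simulation from invented constants; scatter was added.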